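**Strategy**

Each outer ring is disconnected into a ketone C3 unit (the C(CH3)2 carbon, the adjacent C–OH carbon and the butanoyl-bearing carbon) and a malonyl C3 unit. 3-Methylbut-3-en-2-one is converted into the regiodefined silyl enol ether Me2C=C(OSiEt3)CH3, which the key step, an Effenberger-type [3+3] annulation, C-acylates twice with malonyl dichloride: first at the C(CH3)2 carbon, then at the methyl carbon, onto the carbonyl para to C(CH3)2. This closes the 4,4-dimethylcyclohexane-1,3,5-trione ring (filicinic acid) in one operation and exploits the quaternary carbon, which forbids aromatisation and leaves one enolisable site for ring closure. Filicinic acid is mirror-symmetric, so C-butanoylation needs no regiocontrol; double methylene bridging of 2,4,6-trihydroxybutyrophenone completes the trimer.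

Key step: step 2

Remark: the three starting materials are taken as purchasable, and the target is treated as one tautomer of a rapidly equilibrating enol set.

**Route**

Step 1
Reactants: 1 3-methylbut-3-en-2-one
Product: 2 triethyl[(3-methylbut-2-en-2-yl)oxy]silane
Conditions: Et3SiH (1.1 equiv), RhCl(PPh3)3 (0.5 mol %), neat, 50 °C; distillation under reduced pressure
Reagents that add atoms: triethylsilane, CC[SiH](CC)CC
Why: Rh-catalysed 1,4-hydrosilylation of an enone with a monohydrosilane should place hydrogen on the terminal CH2 and silicon on oxygen, so the fully substituted silyl enol ether forms regiospecifically (no E/Z issue, since the enol carbon carries two methyl groups).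

Step 2
Reactants: 2 triethyl[(3-methylbut-2-en-2-yl)oxy]silane; 3 malonyl dichloride (1.1 equiv)
Product: 5 filicinic acid (3,5-dihydroxy-4,4-dimethylcyclohexa-2,5-dien-1-one), via 4,4-dimethyl-3,5-dioxohexanoyl chloride 4 (not isolated)
Conditions: Et2O, −20 °C to rt, 24 h; then aq KOH, BnEt3NCl (cat.), rt; then aq HCl to pH 1
Reagents that add atoms: none
Why: Malonyl dichloride should acylate the tetrasubstituted enol carbon of 2 (Mukaiyama-type C-acylation with loss of Et3SiCl), which makes the C(CH3)2–C(=O) bond (in the target the C(CH3)2–C(OH) bond on the side of the methylene bridge) and gives the acid chloride 4. In the basic phase-transfer stage the enolate of the methyl ketone in 4 should attack the acid chloride carbon (or the acylketene formed from it by loss of HCl), which makes the bond between the later butanoyl-bearing carbon and the ring carbonyl para to C(CH3)2 and closes the six-membered carbocycle in a 6-(enolendo)-exo-trig manner. The closest known reaction type is the Effenberger cyclisation of cyclohexanone silyl and methyl enol ethers with malonyl dichloride to bicyclo[3.3.1]nonane-2,4,9-triones, applied here to an acyclic ketone. No stereocentre is formed. The step needs the first C–C bond at the more substituted α-carbon and C- rather than O-acylation in the ring closure: the regiodefined enol ether secures the former, after which the quaternary carbon leaves the methyl group as the only enolisable position next to the ketone, and the C-acylated product is drained as its strongly stabilised triketone enolate. The geminal methyl groups should also favour ring closure (Thorpe–Ingold effect).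

Step 3
Reactants: 5 filicinic acid
Product: 6 butyrylfilicinic acid (2-butanoyl-3,5-dihydroxy-4,4-dimethylcyclohexa-2,5-dien-1-one)
Conditions: PrCOCl (1.05 equiv), AlCl3 (2.5 equiv), PhNO2, 0 °C to rt; then ice/aq HCl
Reagents that add atoms: butanoyl chloride, CCCC(Cl)=O
Why: Friedel–Crafts-type C-acylation of the enolised cyclic 1,3-diketone carbon (any enol ester formed first should undergo a Fries-type shift under AlCl3); the two ring CH positions of 5 are interchanged by its mirror plane, so one constitution results, and the new acyl group deactivates the ring against a second acylation.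

Step 4
Reactants: 6 butyrylfilicinic acid (2.2 equiv); 7 1-(2,4,6-trihydroxyphenyl)butan-1-one
Product: 9 target (filixic acid BBB), via mono-bridged dimer 8 (not isolated)
Conditions: 37% aq CH2O (2.0 equiv, slow addition), 1% aq KOH, 0 °C to rt; then 1 M HCl
Reagents that add atoms: formaldehyde, C=O
Why: Base-mediated hydroxymethylation, loss of hydroxide to a quinone-methide-type acceptor and conjugate addition of the partner enolate (the classical methylene bridging of acylphloroglucinols in dilute alkali) should give the trimer, because 6 has one free nucleophilic ring carbon and 7 has two.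

**Compound list**

1 | 3-methylbut-3-en-2-one | CC(=O)C(C)=C | starting material
2 | triethyl[(3-methylbut-2-en-2-yl)oxy]silane | CC(O[Si](CC)(CC)CC)=C(C)C | intermediate
3 | malonyl dichloride (propanedioyl dichloride) | O=C(Cl)CC(=O)Cl | starting material
4 | 4,4-dimethyl-3,5-dioxohexanoyl chloride (formed in the flask in step 2) | CC(=O)C(C)(C)C(=O)CC(=O)Cl | intermediate
5 | filicinic acid, 3,5-dihydroxy-4,4-dimethylcyclohexa-2,5-dien-1-one | CC1(C)C(O)=CC(=O)C=C1O | intermediate
6 | butyrylfilicinic acid, 2-butanoyl-3,5-dihydroxy-4,4-dimethylcyclohexa-2,5-dien-1-one | CCCC(=O)C1=C(O)C(C)(C)C(O)=CC1=O | intermediate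
7 | 1-(2,4,6-trihydroxyphenyl)butan-1-one | CCCC(=O)c1c(O)cc(O)cc1O | starting material
8 | 2-butanoyl-6-[(3-butanoyl-2,4,6-trihydroxyphenyl)methyl]-3,5-dihydroxy-4,4-dimethylcyclohexa-2,5-dien-1-one (mono-bridged dimer, formed in the flask in step 4) | CCCC(=O)C1=C(O)C(C)(C)C(O)=C(Cc2c(O)cc(O)c(C(=O)CCC)c2O)C1=O | intermediate
9 | 1-{3,5-bis[(5-butanoyl-2,4-dihydroxy-3,3-dimethyl-6-oxocyclohexa-1,4-dien-1-yl)methyl]-2,4,6-trihydroxyphenyl}butan-1-one (filixic acid BBB; no stereocentre) | CCCC(=O)C1=C(O)C(C)(C)C(O)=C(Cc2c(O)c(CC3=C(O)C(C)(C)C(O)=C(C(=O)CCC)C3=O)c(O)c(C(=O)CCC)c2O)C1=O | target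

**Count**

Total steps: 4. Longest linear sequence: 4 steps (1 → 2 → 5 → 6 → 9).

**Steps most likely to fail**

1. Step 2. Hydrolysis of the acid chloride function (followed by decarboxylation), or O-acylation, may outrun the second C-acylation in the aqueous basic stage. Fallback: setting out from 2, ZnCl2-mediated C-acylation with methyl 3-chloro-3-oxopropanoate in CH2Cl2 should give methyl 4,4-dimethyl-3,5-dioxohexanoate F1. NaOMe in MeOH at reflux should then close the ring by a Dieckmann-type condensation of the methyl ketone onto the ester, which comes back to the route at 5. The two ring bonds are then made in two separate operations.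

2. Step 4. The three-component coupling is statistical: self-bridging of 6, oligomerisation of 7 through formaldehyde and base-induced scrambling of methylene bridges may compete with the 2:1 cross-coupling. Fallback: setting out from 7, a Mannich reaction with aqueous formaldehyde and dimethylamine (2 equiv each, EtOH, rt) should give 1-{3,5-bis[(dimethylamino)methyl]-2,4,6-trihydroxyphenyl}butan-1-one F2. Heating F2 with 6 (2 equiv) in dioxane at 100 °C should release the two o-quinone methides one after the other, each trapped by conjugate addition of 6, which comes back to the route at 9.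

3. Step 3. O-acylation without migration to carbon, or a second acylation, may lower the yield of the mono-C-acyl compound. Fallback: setting out from 5, butanoyl chloride and pyridine in CH2Cl2 at 0 °C should give the enol ester 5-hydroxy-6,6-dimethyl-3-oxocyclohexa-1,4-dien-1-yl butanoate F3. Catalytic DMAP in MeCN should then effect the O-to-C 1,3-acyl shift known for enol esters of cyclic 1,3-diones, which comes back to the route at 6.

**Further compounds**

F1 | step 2 | methyl 4,4-dimethyl-3,5-dioxohexanoate | COC(=O)CC(=O)C(C)(C)C(C)=O
F2 | step 4 | 1-{3,5-bis[(dimethylamino)methyl]-2,4,6-trihydroxyphenyl}butan-1-one | CCCC(=O)c1c(O)c(CN(C)C)c(O)c(CN(C)C)c1O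
F3 | step 3 | 5-hydroxy-6,6-dimethyl-3-oxocyclohexa-1,4-dien-1-yl butanoate | CCCC(=O)OC1=CC(=O)C=C(O)C1(C)C
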